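Both benzene rings of lepidine C carry their imidazolylmethyl carbon meta to an oxygenated carbon (C-OMe in ring A, the bridging C-O in ring B). This is the pattern of a 3-alkoxycyclohex-2-enone whose C1 carbonyl marks the benzylic position, so both ring-CH2 bonds are cut there. The precursor is an O-linked bis(vinylogous ester): 3-methoxycyclohexenone (ring A) carrying at C6 the enol oxygen of a second cyclohexenone (ring B). In one operation two laterally metallated 2-methyl-1-tritylimidazoles add 1,2 to the two C1 carbonyls and form both ring-CH2 C-C bonds. Twofold dehydration, DDQ dehydrogenation and detritylation then give the diaryl ether.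

Key step: step 6

Remark: the target has no stereocentre; 4 and 7 are racemates, 12 is a diastereomer mixture and 13 a mixture of double-bond isomers of one oxidation level, all of which converge at 14.

Step 1
Reactants: 1 cyclohexane-1,3-dione
Product: 2 3-methoxycyclohex-2-en-1-one
Conditions: HC(OMe)3, p-TsOH·H2O (cat.), MeOH, 23 °C
Reagents that add atoms: trimethyl orthoformate COC(OC)OC; methanol CO
Why: Acid-catalysed vinylogous esterification, in which the enol of the 1,3-dione is O-methylated via its oxocarbenium ion and the orthoformate consumes the water, driving the equilibrium to the 3-methoxy enone.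

Step 2
Reactants: 2 3-methoxycyclohex-2-en-1-one
Product: 4 6-hydroxy-3-methoxycyclohex-2-en-1-one (racemic), via lithium dienolate 3 (not isolated)
Conditions: LiN(i-Pr)2 (LDA), THF, −78 °C; then (±)-trans-2-(phenylsulfonyl)-3-phenyloxaziridine, THF, −78 °C; sat. aq. NH4Cl
Reagents that add atoms: 2-(phenylsulfonyl)-3-phenyloxaziridine O=S(=O)(N1OC1c1ccccc1)c1ccccc1
Why: The amide base deprotonates a 3-alkoxycyclohexenone kinetically at the alpha-prime carbon C6 (cross-conjugated dienolate, the regiochemistry of Stork-Danheiser alkylations) and the N-sulfonyloxaziridine transfers oxygen to that carbon (Davis enolate hydroxylation), creating the C6 stereocentre as a racemate that is erased later.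

Step 3
Reactants: 1 cyclohexane-1,3-dione
Product: 5 3-chlorocyclohex-2-en-1-one
Conditions: (COCl)2, DMF (cat.), CH2Cl2, 0 → 23 °C
Reagents that add atoms: oxalyl chloride O=C(Cl)C(=O)Cl
Why: Vilsmeier-type activation, in which the chloroiminium ion formed from oxalyl chloride and DMF activates the enol oxygen and chloride adds and eliminates at C3 to give the vinylogous acid chloride.

Step 4
Reactants: 4 6-hydroxy-3-methoxycyclohex-2-en-1-one (racemic); 5 3-chlorocyclohex-2-en-1-one
Product: 7 3-methoxy-6-[(3-oxocyclohex-1-en-1-yl)oxy]cyclohex-2-en-1-one (racemic), via vinylogous acylammonium chloride 6 (not isolated)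
Conditions: DABCO (20 mol%), Cs2CO3, 4 Å molecular sieves, MeCN, 0 → 23 °C
Reagents that add atoms: none
Why: Conjugate addition-elimination (vinylogous acyl substitution) under nucleophilic catalysis, in which DABCO displaces chloride to give a more electrophilic ammonium enone that the caesium alkoxide of the ketol attacks at C3 with release of DABCO, so the future diaryl ether C-O bond is made at an unhindered sp2 carbon while the racemic C6 centre is untouched.

Step 5
Reactants: 8 2-methyl-1H-imidazole
Product: 9 2-methyl-1-trityl-1H-imidazole
Conditions: TrCl, Et3N, DMF, 23 °C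
Reagents that add atoms: trityl chloride ClC(c1ccccc1)(c1ccccc1)c1ccccc1
Why: N-Tritylation through the trityl cation (SN1 alkylation of the azole nitrogen), which masks the N-H and shields C5 so that the later metallation is directed to the 2-methyl group.

Step 6
Reactants: 7 3-methoxy-6-[(3-oxocyclohex-1-en-1-yl)oxy]cyclohex-2-en-1-one (racemic); 9 2-methyl-1-trityl-1H-imidazole
Product: 12 bis(tertiary allylic carbinol) 6-({3-hydroxy-3-[(1-tritylimidazol-2-yl)methyl]cyclohex-1-en-1-yl}oxy)-3-methoxy-1-[(1-tritylimidazol-2-yl)methyl]cyclohex-2-en-1-ol (diastereomer mixture), via lithiomethyl imidazole 10 (not isolated), via organocerium reagent 11 (not isolated)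
Conditions: 9 (3 equiv), n-BuLi, THF, −78 → −40 °C; anhydrous CeCl3, THF, −78 °C; then 7, THF, −78 °C; sat. aq. NaHCO3 quench, Celite filtration, Et3N-deactivated silica
Reagents that add atoms: none
Why: Proposed new method: n-BuLi removes a proton from the 2-methyl group of 9 (lateral lithiation to an aza-allyl anion), transmetallation with CeCl3 gives a less basic, oxophilic organocerium reagent, and two of these add 1,2 to the C1 carbonyl of ring A and of ring B of 7, forming both ring-CH2 C-C bonds, after which a bicarbonate work-up protonates the alkoxides without hydrolysing either gamma-alkoxy allylic carbinol. The closest known reactions are the first stage of the Stork-Danheiser sequence (1,2-addition of organolithiums to 3-alkoxycyclohex-2-enones) and organocerium additions to enolisable ketones; the new element is the twofold addition to an O-linked bis(vinylogous ester) with isolation of the unhydrolysed adduct. No ring is closed. The two new carbinol centres form without control beside the racemic C6 centre, so 12 is a diastereomer mixture, which is of no consequence because all three sp3 centres become sp2 in steps 7 and 8. The step needs carbonyl addition to beat enolisation at C6 of ring A and addition-elimination at the oxygen-bearing C3 of ring B; the cross-conjugated vinylogous ester carbonyls, the activation of the ring A carbonyl by its alpha-oxygen, the low temperature, the excess of reagent and the cerium counter-ion are expected to secure this.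

Step 7
Reactants: 12 bis(tertiary allylic carbinol) (diastereomer mixture)
Product: 13 bis(alkoxycyclohexadiene) 1-methoxy-3-[(1-tritylimidazol-2-yl)methyl]-4-({3-[(1-tritylimidazol-2-yl)methyl]cyclohexa-1,3-dien-1-yl}oxy)cyclohexa-1,3-diene (drawn isomer of a crude double-bond isomer mixture)
Conditions: Burgess reagent (3 equiv), Et3N (0.2 equiv), toluene, 23 → 50 °C; filtration through basic alumina, used at once
Reagents that add atoms: none
Why: Burgess dehydration, in which each tertiary allylic carbinol forms a sulfamate ester that ionises to an alkoxy-stabilised allyl cation and loses a neighbouring proton within the ion pair under anhydrous non-acidic conditions, so the enol ethers, the bridging oxygen and the trityl groups should survive and every double-bond isomer formed has the same oxidation level.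

Step 8
Reactants: 13 bis(alkoxycyclohexadiene) (crude isomer mixture)
Product: 14 N,N'-ditrityl lepidine C, 2-{[5-methoxy-2-(3-{[1-tritylimidazol-2-yl]methyl}phenoxy)phenyl]methyl}-1-tritylimidazole
Conditions: DDQ (2.05 equiv, added slowly), solid NaHCO3, CH2Cl2, 0 °C
Reagents that add atoms: none
Why: Quinone dehydrogenation, in which DDQ abstracts an allylic hydride from each electron-rich alkoxydiene to give an oxygen-stabilised cyclohexadienyl cation that loses a proton to the arene (the known aromatisation of alkoxycyclohexadienes to aryl ethers), with bicarbonate neutralising the hydroquinone so that no enol ether is hydrolysed before it aromatises and with the cold, near-stoichiometric oxidant sparing the CH2 links.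

Step 9
Reactants: 14 N,N'-ditrityl lepidine C
Product: 15 lepidine C, 2-{[5-methoxy-2-(3-(1H-imidazol-2-ylmethyl)phenoxy)phenyl]methyl}-1H-imidazole
Conditions: AcOH–H2O (4:1), 60 °C; then aq. NaHCO3
Reagents that add atoms: none
Why: Acid-mediated SN1 detritylation, in which each protonated imidazole departs from the stabilised trityl cation that water captures as triphenylmethanol, while the diaryl ether, the methyl ether and the CH2 links are inert to warm aqueous acetic acid.

Compound list
1 | cyclohexane-1,3-dione | O=C1CCCC(=O)C1 | starting material
2 | 3-methoxycyclohex-2-en-1-one | COC1=CC(=O)CCC1 | intermediate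
3 | lithium 5-methoxycyclohexa-1,5-dien-1-olate (kinetic dienolate of 2) | COC1=CC(O[Li])=CCC1 | intermediate
4 | 6-hydroxy-3-methoxycyclohex-2-en-1-one (racemic) | COC1=CC(=O)C(O)CC1 | intermediate
5 | 3-chlorocyclohex-2-en-1-one | O=C1C=C(Cl)CCC1 | intermediate
6 | 1-(3-oxocyclohex-1-en-1-yl)-4-aza-1-azoniabicyclo[2.2.2]octane chloride | O=C1C=C(CCC1)[N+]12CCN(CC1)CC2.[Cl-] | intermediate
7 | 3-methoxy-6-[(3-oxocyclohex-1-en-1-yl)oxy]cyclohex-2-en-1-one (racemic) | COC1=CC(=O)C(OC2=CC(=O)CCC2)CC1 | intermediate
8 | 2-methyl-1H-imidazole | Cc1ncc[nH]1 | starting material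
9 | 2-methyl-1-trityl-1H-imidazole | Cc1nccn1C(c1ccccc1)(c1ccccc1)c1ccccc1 | intermediate
10 | 2-(lithiomethyl)-1-trityl-1H-imidazole | [Li]Cc1nccn1C(c1ccccc1)(c1ccccc1)c1ccccc1 | intermediate
11 | dichloro[(1-tritylimidazol-2-yl)methyl]cerium | Cl[Ce](Cl)Cc1nccn1C(c1ccccc1)(c1ccccc1)c1ccccc1 | intermediate
12 | 6-({3-hydroxy-3-[(1-tritylimidazol-2-yl)methyl]cyclohex-1-en-1-yl}oxy)-3-methoxy-1-[(1-tritylimidazol-2-yl)methyl]cyclohex-2-en-1-ol (diastereomer mixture) | COC1=CC(O)(Cc2nccn2C(c2ccccc2)(c2ccccc2)c2ccccc2)C(OC2=CC(O)(Cc3nccn3C(c3ccccc3)(c3ccccc3)c3ccccc3)CCC2)CC1 | intermediate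
13 | 1-methoxy-3-[(1-tritylimidazol-2-yl)methyl]-4-({3-[(1-tritylimidazol-2-yl)methyl]cyclohexa-1,3-dien-1-yl}oxy)cyclohexa-1,3-diene (drawn isomer of the mixture) | COC1=CC(Cc2nccn2C(c2ccccc2)(c2ccccc2)c2ccccc2)=C(OC2=CC(Cc3nccn3C(c3ccccc3)(c3ccccc3)c3ccccc3)=CCC2)CC1 | intermediate
14 | N,N'-ditrityl lepidine C | COc1ccc(Oc2cccc(Cc3nccn3C(c3ccccc3)(c3ccccc3)c3ccccc3)c2)c(Cc2nccn2C(c2ccccc2)(c2ccccc2)c2ccccc2)c1 | intermediate
15 | lepidine C | COc1ccc(Oc2cccc(Cc3ncc[nH]3)c2)c(Cc2ncc[nH]2)c1 | target

Total step count: 9 steps.
Longest linear sequence: 7 steps (1 → 2 → 4 → 7 → 12 → 13 → 14 → 15). Steps 3 and 5 supply the two side branches.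

Steps most likely to fail

1. Step 6 (proposed new method). Several processes may outrun the second carbonyl addition: proton transfer from C6 of ring A to the carbanion, addition-elimination at the oxygen-bearing C3 of ring B that cuts the ether link, and migration of the ring B enone unit onto the newly formed ring A alkoxide. The adduct may also hydrolyse during isolation. The fallback uses known chemistry, sets out from 9 and returns at 14. Commercial 2-bromo-4-methoxyphenol and (3-bromophenyl)boronic acid are joined by a Chan-Lam coupling (Cu(OAc)2, pyridine, 4 Å molecular sieves, CH2Cl2, air, 23 °C) to 2-bromo-1-(3-bromophenoxy)-4-methoxybenzene F1. Compound 9 is lithiated to 10 as in step 6 and transmetallated with ZnCl2 to chloro[(1-tritylimidazol-2-yl)methyl]zinc F2. A twofold Negishi coupling of F2 with F1 (Pd(OAc)2, SPhos, THF, 60 °C) should then give 14, which continues with step 9.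

2. Step 7. Sulfamate formation at the hindered ring A carbinol may be slow, and traces of acid or water may divert the allyl cation to an enone with loss of an enol-ether oxygen. The fallback sets out from 12 and returns at 13. Compound 12 is deprotonated with KN(SiMe3)2 and acylated with methyl chloroformate (THF, −78 °C) to the bis(methyl carbonate) F3. Zerovalent palladium (Pd(PPh3)4, Et3N, THF, 50 °C) then ionises each allylic carbonate to a pi-allyl complex that undergoes beta-hydride elimination, the known palladium-catalysed conversion of allylic carbonates into 1,3-dienes. This should give 13 under neutral conditions.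

3. Step 8. Hydride abstraction may continue at the CH2 between arene and imidazole (over-oxidation), or an enol ether may be cleaved by the acidic hydroquinone before its ring has aromatised, with loss of the bridging oxygen. The fallback sets out from 7 and returns at 14; it moves the dehydrogenation ahead of C-C bond formation, to a stage without imidazoles or trityl groups. Compound 7 is converted with LiN(i-Pr)2 and Me3SiCl (THF, −78 °C) into the bis(trimethylsilyl dienol ether) F4. Saegusa-Ito oxidation (Pd(OAc)2, MeCN, 23 °C) and tautomerisation of the dienones should give 2-(3-hydroxyphenoxy)-5-methoxyphenol F5. Tf2O and pyridine (CH2Cl2, 0 °C) give the bis(triflate) F6. Twofold Negishi coupling of F6 with the zinc reagent chloro[(1-tritylimidazol-2-yl)methyl]zinc F2, made from 9 as above (Pd(OAc)2, SPhos, THF, 60 °C), should then place both arms on the former carbonyl carbons and give 14.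

Further compounds
F1 | step 6 | 2-bromo-1-(3-bromophenoxy)-4-methoxybenzene | COc1ccc(Oc2cccc(Br)c2)c(Br)c1
F2 | step 6 | chloro[(1-tritylimidazol-2-yl)methyl]zinc | Cl[Zn]Cc1nccn1C(c1ccccc1)(c1ccccc1)c1ccccc1
F3 | step 7 | bis(methyl carbonate) of 12 | COC1=CC(OC(=O)OC)(Cc2nccn2C(c2ccccc2)(c2ccccc2)c2ccccc2)C(OC2=CC(OC(=O)OC)(Cc3nccn3C(c3ccccc3)(c3ccccc3)c3ccccc3)CCC2)CC1
F4 | step 8 | bis(trimethylsilyl dienol ether) of 7 | COC1=CC(O[Si](C)(C)C)=C(OC2=CC(O[Si](C)(C)C)=CCC2)CC1
F5 | step 8 | 2-(3-hydroxyphenoxy)-5-methoxyphenol | COc1ccc(Oc2cccc(O)c2)c(O)c1
F6 | step 8 | 5-methoxy-2-[3-(trifluoromethylsulfonyloxy)phenoxy]phenyl trifluoromethanesulfonate | COc1ccc(Oc2cccc(OS(=O)(=O)C(F)(F)F)c2)c(OS(=O)(=O)C(F)(F)F)c1
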